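**Plan**

- Side-chain carbons are counted C1–C12 from the ring-bound alkyne carbon. Retrosynthetically the C10 carbinol is taken back to a ketone and the C8–C9 bond is cut by a retro-Claisen. This is possible because the E-alkene C6=C7(CH3), the methylenes C8 and C9 and the C10 carbonyl form a γ,δ-unsaturated ketone, which maps onto a 2-methylallylic alcohol (C6 carbinol, C7=C8) plus a C9–C12 hydroxy ketal.
- The remaining cuts are aryl–C1 and C2–C3 (two Sonogashira couplings on acetylene), C6–C7 (Grignard addition) and C4–C5 (enolate alkylation with 2,3-dibromopropene).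
- Forward order: C4–C5, C6–C7, C2–C3, aryl–C1, then C8–C9 together with the E-alkene. No ring is formed; the benzene ring is bought as methyl 4-hydroxy-3-iodobenzoate.
- Stereochemistry: the E geometry comes from the chair transition state of the rearrangement. The only stereocentre (10S) comes from a catalyst-controlled CBS reduction of the C10 ketone. The racemic C6 carbinol of the precursor is erased in the rearrangement.
- Protecting groups: phenol as pivalate and acid as methyl ester, both removed with LiOH in the last step.

Key step: step 9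

Assumptions: the carbinol carbon of precursor 14 is carried as the racemate, since the rearrangement turns it into an sp2 carbon. 3,3-Dimethoxy-2-methylbutan-2-ol is treated as not purchasable and is made in step 8.

**Route**

Step 1
Reactants: 1 tert-butyl acetate; 2 2,3-dibromopropene
Product: 4 tert-butyl 4-bromopent-4-enoate, via lithium enolate of tert-butyl acetate 3 (not isolated)
Conditions: LiN(i-Pr)2 (LDA, 1.2 equiv), THF, −78 °C; then 2 (1.0 equiv), −78 → 0 °C
Reagents that add atoms: none
Why: Ester enolate alkylation, in which the lithium enolate of the tert-butyl ester (slow to self-condense at −78 °C) should displace the allylic bromide of 2 while the vinylic C–Br bond is inert to substitution; direct and allylically transposed attack give the same product.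

Step 2
Reactants: 4 tert-butyl 4-bromopent-4-enoate
Product: 6 4-bromopent-4-enal, via aluminium hemiacetal 5 (not isolated)
Conditions: i-Bu2AlH (DIBAL-H, 1.1 equiv), CH2Cl2, −78 °C; MeOH, then aq. KNaC4H4O6 (potassium sodium tartrate); used as a concentrated solution because of its volatility
Reagents that add atoms: none
Why: Partial ester reduction with i-Bu2AlH, in which the tetrahedral aluminium hemiacetal 5 should persist at −78 °C and release the aldehyde only on work-up, so that over-reduction is avoided and the vinyl bromide is untouched.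

Step 3
Reactants: 6 4-bromopent-4-enal; 7 isopropenylmagnesium bromide
Product: 8 6-bromo-2-methylhepta-1,6-dien-3-ol (racemic)
Conditions: THF, −78 → 0 °C; aq. NH4Cl
Reagents that add atoms: none
Why: Grignard 1,2-addition of an alkenylmagnesium halide to an unhindered aldehyde should give the 2-methylallylic alcohol without halogen–magnesium exchange at the vinyl bromide, and its configuration is irrelevant because step 9 destroys it.

Step 4
Reactants: 8 6-bromo-2-methylhepta-1,6-dien-3-ol; 9 ethynyltrimethylsilane
Product: 10 2-methyl-6-methylidene-8-(trimethylsilyl)oct-1-en-7-yn-3-ol (racemic)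
Conditions: PdCl2(PPh3)2 (3 mol%), CuI (6 mol%), Et3N, THF, 50 °C, sealed vessel, degassed
Reagents that add atoms: none
Why: Sonogashira coupling, in which the 2-bromoalkene should add oxidatively to zerovalent palladium generated in the flask and take the alkynyl group from the copper acetylide, while the silyl cap prevents double coupling and the free hydroxyl is tolerated.

Step 5
Reactants: 10 2-methyl-6-methylidene-8-(trimethylsilyl)oct-1-en-7-yn-3-ol
Product: 11 2-methyl-6-methylideneoct-1-en-7-yn-3-ol (racemic)
Conditions: K2CO3 (0.2 equiv), MeOH, 0 °C → rt; used without prolonged storage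
Reagents that add atoms: none
Why: Base-catalysed protodesilylation of the alkynylsilane by methoxide should free the terminal alkyne, and nothing else in the molecule is sensitive to mild carbonate in methanol.

Step 6
Reactants: 12 methyl 4-hydroxy-3-iodobenzoate
Product: 13 methyl 4-(2,2-dimethylpropanoyloxy)-3-iodobenzoate (the aryl pivalate)
Conditions: t-BuCOCl (1.2 equiv), Et3N (1.5 equiv), 4-(dimethylamino)pyridine (5 mol%), CH2Cl2, 0 °C → rt
Reagents that add atoms: pivaloyl chloride CC(C)(C)C(Cl)=O
Why: Nucleophile-catalysed O-acylation of the phenol should be clean, and the bulky pivalate keeps the oxygen from adding to the alkyne during coupling and should survive amine bases and the weakly acidic heating of step 9.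

Step 7
Reactants: 11 2-methyl-6-methylideneoct-1-en-7-yn-3-ol; 13 methyl 4-(2,2-dimethylpropanoyloxy)-3-iodobenzoate
Product: 14 methyl 3-(6-hydroxy-7-methyl-3-methylideneoct-7-en-1-ynyl)-4-(pivaloyloxy)benzoate (racemic)
Conditions: PdCl2(PPh3)2 (2 mol%), CuI (4 mol%), Et3N, THF, rt, degassed
Reagents that add atoms: none
Why: Sonogashira coupling of an electron-poor aryl iodide should proceed at room temperature, which suppresses alkyne homocoupling and leaves the aryl ester and the allylic alcohol untouched.

Step 8
Reactants: 15 3-hydroxy-3-methylbutan-2-one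
Product: 16 3,3-dimethoxy-2-methylbutan-2-ol
Conditions: HC(OMe)3 (2 equiv), p-toluenesulfonic acid monohydrate (1 mol%), MeOH, rt; solid K2CO3, then distillation
Reagents that add atoms: trimethyl orthoformate COC(OC)OC; methanol CO
Why: Acid-catalysed dimethyl ketal formation, driven by the orthoformate as water scavenger, should convert the ketone while the tertiary hydroxyl stays free.

Step 9
Reactants: 14 methyl 3-(6-hydroxy-7-methyl-3-methylideneoct-7-en-1-ynyl)-4-(pivaloyloxy)benzoate; 16 3,3-dimethoxy-2-methylbutan-2-ol
Product: 19 methyl 3-[(6E)-11-hydroxy-7,11-dimethyl-3-methylidene-10-oxododec-6-en-1-ynyl]-4-(pivaloyloxy)benzoate, via mixed methyl allyl ketal 17 (not isolated), via allyl vinyl ether 18 (not isolated)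
Conditions: 16 (5 equiv), 2,4-dinitrophenol (0.1 equiv), toluene, 110 °C, MeOH distilled off continuously, trace 2,6-di-tert-butyl-4-methylphenol as radical inhibitor
Reagents that add atoms: none
Why: The weak acid ionises ketal 16 to an oxocarbenium ion that is captured by the secondary allylic hydroxyl of 14 to give mixed ketal 17; loss of the second methanol, with the proton taken from the methyl group (the only enolisable position, since the other α-carbon is fully substituted), gives allyl vinyl ether 18, which undergoes a concerted [3,3]-sigmatropic shift to form the C8–C9 bond and the C10 ketone. The closest known reaction type is the hydroxy-ketal Claisen rearrangement of 2-methylallylic secondary alcohols used to build E-trisubstituted alkenes in terpenoid chains. No ring is closed and no stereocentre is created; the racemic carbinol carbon of 14 becomes the sp2 carbon C6. The selectivity required is E over Z at C6=C7, and it should come from the chair transition state in which the C4–C5 chain on the carbinol carbon is equatorial, since in the axial position it would meet the bulky 2-hydroxypropan-2-yl group on the vinyl ether carbon in a 1,3-diaxial clash. Chemoselectivity rests on the mild, nearly neutral thermal conditions, which the conjugated enyne, the aryl pivalate and the methyl ester should tolerate, and on removal of methanol to drive both exchange steps.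

Step 10
Reactants: 19 methyl 3-[(6E)-11-hydroxy-7,11-dimethyl-3-methylidene-10-oxododec-6-en-1-ynyl]-4-(pivaloyloxy)benzoate
Product: 20 methyl 3-[(6E)-7,11-dimethyl-3-methylidene-10-oxo-11-(trimethylsilyloxy)dodec-6-en-1-ynyl]-4-(pivaloyloxy)benzoate
Conditions: Me3SiCl (1.5 equiv), imidazole (3 equiv), DMF, 0 °C → rt
Reagents that add atoms: chlorotrimethylsilane C[Si](C)(C)Cl
Why: Silyl ether formation at the tertiary hydroxyl removes the group that would otherwise consume borane and deliver hydride without control, and it makes the C11 substituent the clearly larger flank of the ketone.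

Step 11
Reactants: 20 methyl 3-[(6E)-7,11-dimethyl-3-methylidene-10-oxo-11-(trimethylsilyloxy)dodec-6-en-1-ynyl]-4-(pivaloyloxy)benzoate
Product: 23 methyl 3-[(6E,10S)-10,11-dihydroxy-7,11-dimethyl-3-methylidenedodec-6-en-1-ynyl]-4-(pivaloyloxy)benzoate, via catecholborate ester 21 (not isolated), via silyl ether carbinol 22 (not isolated)
Conditions: (R)-1-methyl-3,3-diphenyltetrahydro-1H,3H-pyrrolo[1,2-c][1,3,2]oxazaborole ((R)-Me-CBS, 0.2 equiv), catecholborane (2 equiv), toluene, −78 → −30 °C; MeOH; then 1 M HCl, THF, 0 °C → rt
Reagents that add atoms: none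
Why: Corey–Bakshi–Shibata reduction, in which the ketone should bind to the ring boron with the fully substituted C(CH3)2OSiMe3 group pointing away from the catalyst, so that the (R)-catalyst delivers hydride to the face that gives the (10S)-alcohol (the same sense as acetophenone to (S)-1-phenylethanol); catecholborane at low temperature should neither hydroborate the alkenes and alkyne nor reduce the esters, and the dilute acid work-up removes the silyl group.

Step 12
Reactants: 23 methyl 3-[(6E,10S)-10,11-dihydroxy-7,11-dimethyl-3-methylidenedodec-6-en-1-ynyl]-4-(pivaloyloxy)benzoate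
Product: 25 pestalotioquinol F which is 3-[(6E,10S)-10,11-dihydroxy-7,11-dimethyl-3-methylidenedodec-6-en-1-ynyl]-4-hydroxybenzoic acid, via phenol methyl ester 24 (not isolated)
Conditions: LiOH·H2O (10 equiv), THF/MeOH/H2O (3:1:1), 0 °C → rt (up to 40 °C only if the ester persists), argon; then 1 M HCl to pH 3 at 0 °C
Reagents that add atoms: lithium hydroxide [Li+].[OH-]
Why: Saponification, in which hydroxide should cleave the aryl pivalate first and then the methyl benzoate by acyl substitution, while the low temperature and protic medium keep the phenoxide from adding to the alkyne and the C10 carbinol cannot epimerise.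

**Compound list**

1 | tert-butyl acetate | CC(=O)OC(C)(C)C | starting material
2 | 2,3-dibromopropene | C=C(Br)CBr | starting material
3 | lithium enolate of tert-butyl acetate | C=C(O[Li])OC(C)(C)C | intermediate
4 | tert-butyl 4-bromopent-4-enoate | C=C(Br)CCC(=O)OC(C)(C)C | intermediate
5 | diisobutylaluminium hemiacetal of 4 (4-bromo-1-tert-butoxypent-4-en-1-olate) | C=C(Br)CCC(O[Al](CC(C)C)CC(C)C)OC(C)(C)C | intermediate
6 | 4-bromopent-4-enal | C=C(Br)CCC=O | intermediate
7 | isopropenylmagnesium bromide | C=C(C)[Mg]Br | starting material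
8 | 6-bromo-2-methylhepta-1,6-dien-3-ol (racemic) | C=C(Br)CCC(O)C(C)=C | intermediate
9 | ethynyltrimethylsilane | C#C[Si](C)(C)C | starting material
10 | 2-methyl-6-methylidene-8-(trimethylsilyl)oct-1-en-7-yn-3-ol (racemic) | C=C(C)C(O)CCC(=C)C#C[Si](C)(C)C | intermediate
11 | 2-methyl-6-methylideneoct-1-en-7-yn-3-ol (racemic) | C=C(C)C(O)CCC(=C)C#C | intermediate
12 | methyl 4-hydroxy-3-iodobenzoate | COC(=O)c1ccc(O)c(I)c1 | starting material
13 | methyl 4-(2,2-dimethylpropanoyloxy)-3-iodobenzoate | COC(=O)c1ccc(OC(=O)C(C)(C)C)c(I)c1 | intermediate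
14 | methyl 3-(6-hydroxy-7-methyl-3-methylideneoct-7-en-1-ynyl)-4-(pivaloyloxy)benzoate (racemic) | COC(=O)c1ccc(OC(=O)C(C)(C)C)c(C#CC(=C)CCC(O)C(C)=C)c1 | intermediate
15 | 3-hydroxy-3-methylbutan-2-one | CC(=O)C(C)(C)O | starting material
16 | 3,3-dimethoxy-2-methylbutan-2-ol | COC(C)(OC)C(C)(C)O | intermediate
17 | methyl 3-[6-(3-hydroxy-2-methoxy-3-methylbutan-2-yloxy)-7-methyl-3-methylideneoct-7-en-1-ynyl]-4-(pivaloyloxy)benzoate (mixed ketal, diastereomer mixture) | COC(=O)c1ccc(OC(=O)C(C)(C)C)c(C#CC(=C)CCC(OC(C)(OC)C(C)(C)O)C(C)=C)c1 | intermediate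
18 | methyl 3-[6-(3-hydroxy-3-methylbut-1-en-2-yloxy)-7-methyl-3-methylideneoct-7-en-1-ynyl]-4-(pivaloyloxy)benzoate (allyl vinyl ether, racemic) | COC(=O)c1ccc(OC(=O)C(C)(C)C)c(C#CC(=C)CCC(OC(=C)C(C)(C)O)C(C)=C)c1 | intermediate
19 | methyl 3-[(6E)-11-hydroxy-7,11-dimethyl-3-methylidene-10-oxododec-6-en-1-ynyl]-4-(pivaloyloxy)benzoate | COC(=O)c1ccc(OC(=O)C(C)(C)C)c(C#CC(=C)CC/C=C(\C)CCC(=O)C(C)(C)O)c1 | intermediate
20 | methyl 3-[(6E)-7,11-dimethyl-3-methylidene-10-oxo-11-(trimethylsilyloxy)dodec-6-en-1-ynyl]-4-(pivaloyloxy)benzoate | COC(=O)c1ccc(OC(=O)C(C)(C)C)c(C#CC(=C)CC/C=C(\C)CCC(=O)C(C)(C)O[Si](C)(C)C)c1 | intermediate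
21 | catecholborate ester of the (10S)-carbinol, C11 hydroxyl as trimethylsilyl ether | COC(=O)c1ccc(OC(=O)C(C)(C)C)c(C#CC(=C)CC/C=C(\C)CC[C@H](OB2Oc3ccccc3O2)C(C)(C)O[Si](C)(C)C)c1 | intermediate
22 | methyl 3-[(6E,10S)-10-hydroxy-7,11-dimethyl-3-methylidene-11-(trimethylsilyloxy)dodec-6-en-1-ynyl]-4-(pivaloyloxy)benzoate | COC(=O)c1ccc(OC(=O)C(C)(C)C)c(C#CC(=C)CC/C=C(\C)CC[C@H](O)C(C)(C)O[Si](C)(C)C)c1 | intermediate
23 | methyl 3-[(6E,10S)-10,11-dihydroxy-7,11-dimethyl-3-methylidenedodec-6-en-1-ynyl]-4-(pivaloyloxy)benzoate | COC(=O)c1ccc(OC(=O)C(C)(C)C)c(C#CC(=C)CC/C=C(\C)CC[C@H](O)C(C)(C)O)c1 | intermediate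
24 | methyl 3-[(6E,10S)-10,11-dihydroxy-7,11-dimethyl-3-methylidenedodec-6-en-1-ynyl]-4-hydroxybenzoate | COC(=O)c1ccc(O)c(C#CC(=C)CC/C=C(\C)CC[C@H](O)C(C)(C)O)c1 | intermediate
25 | pestalotioquinol F, 3-[(6E,10S)-10,11-dihydroxy-7,11-dimethyl-3-methylidenedodec-6-en-1-ynyl]-4-hydroxybenzoic acid | C=C(C#Cc1cc(C(=O)O)ccc1O)CC/C=C(\C)CC[C@H](O)C(C)(C)O | target

**Step count and risks**

Total step count: 12. Longest linear sequence: 10 steps (steps 1–5, 7, 9–12, from tert-butyl acetate and 2,3-dibromopropene); steps 6 and 8 supply the two side branches.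

Steps most likely to fail:

1. Step 9. At 110 °C the conjugated aryl enyne may oligomerise, the allylic alcohol may dehydrate under the acid, or exchange may stall before the vinyl ether stage, so that rearrangement is outrun by decomposition. Fallback: the rearrangement is moved ahead of both cross-couplings, onto bromo dienol 8, which is as simple as the terpenoid alcohols on which this reaction is established. Heating 8 with 16 and 2,4-dinitrophenol should lead through 3-(6-bromo-2-methylhepta-1,6-dien-3-yloxy)-3-methoxy-2-methylbutan-2-ol F1 and 3-(6-bromo-2-methylhepta-1,6-dien-3-yloxy)-2-methylbut-3-en-2-ol F2 (neither isolated) to (E)-10-bromo-2-hydroxy-2,6-dimethylundeca-6,10-dien-3-one F3. Sonogashira coupling of F3 with 9 as in step 4 should give (E)-2-hydroxy-2,6-dimethyl-10-methylidene-12-(trimethylsilyl)dodec-6-en-11-yn-3-one F4. K2CO3 in MeOH should then give (E)-2-hydroxy-2,6-dimethyl-10-methylidenedodec-6-en-11-yn-3-one F5, and coupling of F5 with aryl iodide 13 as in step 7 returns to the route at 19.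

2. Step 11. Facial discrimination may be poor if the silyloxy-bearing carbon and the methylene chain are not differentiated enough by the catalyst, or if slow hydride transfer to the hindered ketone lets uncatalysed reduction compete. Fallback: reduction without stereocontrol followed by classical resolution. From 19, NaBH4 in MeOH at 0 °C should give the racemic diol methyl 3-[(6E)-10,11-dihydroxy-7,11-dimethyl-3-methylidenedodec-6-en-1-ynyl]-4-(pivaloyloxy)benzoate F6. Acylation of its secondary hydroxyl with (S)-2-methoxy-2-phenylacetic acid (dicyclohexylcarbodiimide, 4-(dimethylamino)pyridine, CH2Cl2) should give two diastereomeric esters that are separated by chromatography; the shift differences of these esters also allow the configuration to be assigned. The (10S) ester, methyl 3-[(6E,10S)-11-hydroxy-10-[(2S)-2-methoxy-2-phenylacetoxy]-7,11-dimethyl-3-methylidenedodec-6-en-1-ynyl]-4-(pivaloyloxy)benzoate F7, is hydrolysed under the conditions of step 12, which remove the auxiliary together with the pivalate and the methyl ester and return to the route at 25.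

3. Step 12. Saponification of the methyl ester is slowed once the para phenoxide has formed, and during the longer exposure to base the ortho phenoxide may add to the alkyne in a 5-endo-dig closure to a benzofuran. Fallback: the two esters are removed separately and the benzoate is cleaved without hydroxide. From 23, K2CO3 in MeOH at 0 °C should remove only the aryl pivalate and give phenol methyl ester 24, this time isolated. Me3SnOH in 1,2-dichloroethane at 70 °C, followed by aq. KHSO4, should then cleave the methyl ester under nearly neutral conditions and return to the route at 25. This fallback makes no compound outside the compound list (entry F0).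

**Further compounds**

F1 | step 9 | 3-(6-bromo-2-methylhepta-1,6-dien-3-yloxy)-3-methoxy-2-methylbutan-2-ol (mixed ketal, not isolated) | C=C(Br)CCC(OC(C)(OC)C(C)(C)O)C(C)=C
F2 | step 9 | 3-(6-bromo-2-methylhepta-1,6-dien-3-yloxy)-2-methylbut-3-en-2-ol (allyl vinyl ether, not isolated) | C=C(Br)CCC(OC(=C)C(C)(C)O)C(C)=C
F3 | step 9 | (E)-10-bromo-2-hydroxy-2,6-dimethylundeca-6,10-dien-3-one | C=C(Br)CC/C=C(\C)CCC(=O)C(C)(C)O
F4 | step 9 | (E)-2-hydroxy-2,6-dimethyl-10-methylidene-12-(trimethylsilyl)dodec-6-en-11-yn-3-one | C[Si](C)(C)C#CC(=C)CC/C=C(\C)CCC(=O)C(C)(C)O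
F5 | step 9 | (E)-2-hydroxy-2,6-dimethyl-10-methylidenedodec-6-en-11-yn-3-one | C#CC(=C)CC/C=C(\C)CCC(=O)C(C)(C)O
F6 | step 11 | methyl 3-[(6E)-10,11-dihydroxy-7,11-dimethyl-3-methylidenedodec-6-en-1-ynyl]-4-(pivaloyloxy)benzoate (racemic) | COC(=O)c1ccc(OC(=O)C(C)(C)C)c(C#CC(=C)CC/C=C(\C)CCC(O)C(C)(C)O)c1
F7 | step 11 | methyl 3-[(6E,10S)-11-hydroxy-10-[(2S)-2-methoxy-2-phenylacetoxy]-7,11-dimethyl-3-methylidenedodec-6-en-1-ynyl]-4-(pivaloyloxy)benzoate | COC(=O)c1ccc(OC(=O)C(C)(C)C)c(C#CC(=C)CC/C=C(\C)CC[C@H](OC(=O)[C@@H](OC)c2ccccc2)C(C)(C)O)c1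
F0 | step 12 | none | none
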